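A ratio opens the reckoning: time at 60 °C over the half-life of the starting material, here called the half-lives served.

| setting | east | theta | gamma |
|---|---|---|---|
| starting material | 0.050 M | 0.10 M | 0.10 M |
| partner | 1 equiv | 1.00 equiv | 1.00 equiv |
| temperature | 60 °C |  |  |
| remark | run made earlier | at 60 °C until 1.5 h, from then on at 30 °C | at 60 °C throughout |
| time |  | 8.0 h | 8.0 h |

east run (percent of the starting material charged)

| time / h | target / % | starting material / % |
|---|---|---|
| 0.667 | 0.9 | 74.8 |
| 1.33 | 3.8 | 55.6 |
| 2.00 | 7.1 | 41.9 |
| 2.50 | 9.7 | 34.1 |

(each reading ± 0.3 percentage points)

- the earlier runs do not show what temperature does; that part of a forecast is a guess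

1. the winner by amount of target, in percent of the starting material charged; "neither" if no more than 2 percentage points parts them (theta / gamma / neither)
2. how much target is there at the end, in percent of the starting material charged: theta
3. how much target is there at the end, in percent of the starting material charged: gamma

What is that half-life? The last reading of the east run gives a first-order constant of 0.430 h⁻¹, so the starting material halves in 1.61 h, the half-life of the starting material. Put back in, this constant returns 75.0% at the first reading of the east run, against 74.8% read. A first-order half-life carries no concentration, so it is taken over to 0.10 M.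

How many half-lives does each flask serve? Theta serves 0.931 before it cools and gamma 4.97. For these times the half-life reckons 47.6% of the starting material consumed in theta and 96.8% in gamma, twice as much.

Does consumed starting material arrive as target at once? In the east run 65.9% had been consumed at the last reading, but target stood at 9.7%, a share of 14.7%. The rest is a gap in the mass balance of the east run, so target trails consumption there. What 30 °C does to the rates is a guess; if cooling slows them, theta stays behind. This reckoning picks gamma and commits to no yield.

The forecast also names gamma, with 13% for theta and 57% for gamma, and grants that “any side loss would lower it”.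

The flask gives gamma, with 13.4% in theta and 29.5% in gamma, 28 percentage points below the forecast for gamma.

    starting material → intermediate (k = 1.20 × 10⁻⁴ s⁻¹, Ea = 100 kJ mol⁻¹)
    partner + intermediate → target (k = 8.20 × 10⁻⁴ M⁻¹ s⁻¹, Ea = 66.0 kJ mol⁻¹)
    2 intermediate → homo product (k = 6.20 × 10⁻⁴ M⁻¹ s⁻¹, Ea = 73.0 kJ mol⁻¹)
    target ⇌ isomer of the product (K = 1.70, k = 4.20 × 10⁻⁵ s⁻¹, Ea = 102 kJ mol⁻¹, ΔH = −47.0 kJ mol⁻¹)
    (constants at 60 °C)

Gamma also holds 30.2% of homo product at the end, each one counting as two. Its 4.97 half-lives served put 3.20% of starting material in gamma, and the flask holds 3.16%.

The neighbour flask, like gamma but with 0.600 equiv of partner, serves the same 4.97 half-lives, which gives 3.20% of starting material. It holds 3.2%, while its target is lower than gamma's, at 19.8%.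

(The readings were computed on assumed constants; noise was put on by code.)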